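The route cuts ring B of the apigenin half (unit 1, C1'–C6') across C1'–C2' and C5'–C6'. Ring B is a phenol with O on C4', the crowded flavon-8''-yl group on the neighbouring C3', and the pyranone carbon para on C1'. A 2-aryl-1-amino-3-siloxybutadiene imprints exactly this pattern on a propiolate. One Diels–Alder/amine-loss operation therefore builds the whole ring around a C3'–C8'' bond that already exists, which avoids a hindered biaryl coupling. The precursor is the complete, benzyl-protected acacetin half (unit 2) bearing at C8'' a Me2N–CH=C–C(OTBS)=CH2 chain. That chain is grown from an allyl group placed by aromatic Claisen rearrangement.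

Key step: step 9

Assumption: the target SMILES carries no stereodescriptor, so the C3'–C8'' biaryl axis is treated as configurationally undefined and the route has no stereocentre to set. The 1,3-diketones are drawn as their diketo tautomers.

Step 1
Reactants: 1 2,4,6-trihydroxyacetophenone
Product: 2 1-[2,4-bis(benzyloxy)-6-hydroxyphenyl]ethanone
Conditions: BnBr (2.1 equiv), K2CO3 (2.2 equiv), DMF, 25 → 60 °C
Reagents that add atoms: benzyl bromide, BrCc1ccccc1
Why: Williamson etherification should stop after two benzylations because the last phenol is locked in a strong hydrogen bond to the acetyl carbonyl and is the least nucleophilic, so limiting the halide leaves free exactly the OH needed later.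

Step 2
Reactants: 2 1-[2,4-bis(benzyloxy)-6-hydroxyphenyl]ethanone; 3 allyl bromide
Product: 4 1-[2-(allyloxy)-4,6-bis(benzyloxy)phenyl]ethanone
Conditions: K2CO3 (2 equiv), DMF, 60 °C
Reagents that add atoms: none
Why: With surplus base, heat and a reactive allylic halide the chelated phenol is also alkylated (Williamson etherification), and no other acidic O–H remains to compete.

Step 3
Reactants: 4 1-[2-(allyloxy)-4,6-bis(benzyloxy)phenyl]ethanone
Product: 5 1-[3-allyl-4,6-bis(benzyloxy)-2-hydroxyphenyl]ethanone
Conditions: PhNEt2, 200 °C, Ar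
Reagents that add atoms: none
Why: In this aromatic Claisen rearrangement the [3,3] shift goes to C3, the only ortho carbon bearing hydrogen (the other carries the acetyl group), and tautomerisation makes it irreversible, restores the chelated phenol and fixes the allyl group on the future C8''.

Step 4
Reactants: 5 1-[3-allyl-4,6-bis(benzyloxy)-2-hydroxyphenyl]ethanone; 6 4-methoxybenzoyl chloride
Product: 7 1-[3-allyl-4,6-bis(benzyloxy)-2-hydroxyphenyl]-3-(4-methoxyphenyl)propane-1,3-dione
Conditions: LiN(SiMe3)2 (3.2 equiv), THF, −78 → −10 °C; then 6, −78 °C → rt; aq. HCl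
Reagents that add atoms: none
Why: The hindered amide base converts 5 into its phenoxide–enolate dianion, which the acid chloride acylates at carbon (crossed Claisen-type C-acylation, the one-flask equivalent of a Baker–Venkataraman sequence), while the surplus base stores the product as its enolate and is too mild at this temperature to isomerise the allyl group.

Step 5
Reactants: 7 1-[3-allyl-4,6-bis(benzyloxy)-2-hydroxyphenyl]-3-(4-methoxyphenyl)propane-1,3-dione
Product: 8 8-allyl-5,7-bis(benzyloxy)-4'-methoxyflavone
Conditions: p-TsOH·H2O (0.3 equiv), DMSO, 90 °C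
Reagents that add atoms: none
Why: In this acid-catalysed cyclodehydration of an o-hydroxyaryl 1,3-diketone the only free phenol adds to the anisoyl carbonyl in a six-membered closure and water is lost, so the allyl group must end on C8'', and catalytic sulfonic acid leaves the benzyl ethers and the alkene untouched.

Step 6
Reactants: 8 8-allyl-5,7-bis(benzyloxy)-4'-methoxyflavone
Product: 9 5,7-bis(benzyloxy)-4'-methoxy-8-(2-oxopropyl)flavone
Conditions: PdCl2 (10 mol %), CuCl, O2 (1 atm), DMF–H2O (7:1), rt
Reagents that add atoms: water, O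
Why: In the Tsuji–Wacker oxidation divalent palladium activates the terminal alkene for Markovnikov attack of water and β-hydride elimination releases the methyl ketone, a routine conversion of allylarenes into arylacetones that spares the conjugated pyranone double bond and the benzyl ethers.

Step 7
Reactants: 9 5,7-bis(benzyloxy)-4'-methoxy-8-(2-oxopropyl)flavone; 10 N,N-dimethylformamide dimethyl acetal
Product: 11 (E)-5,7-bis(benzyloxy)-8-[1-(dimethylamino)-3-oxobut-1-en-2-yl]-4'-methoxyflavone
Conditions: 10 (5 equiv), toluene, 105 °C, MeOH distilled off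
Reagents that add atoms: none
Why: Aminomethylenation of an active methylene with an amide acetal is known for arylacetones: the benzylic CH2 is the more acidic site and gives the more conjugated product, and the push–pull double bond settles in the E form, with NMe2 anti to the coplanar acetyl group and next to the twisted, therefore slim, aryl ring.

Step 8
Reactants: 11 (E)-5,7-bis(benzyloxy)-8-[1-(dimethylamino)-3-oxobut-1-en-2-yl]-4'-methoxyflavone
Product: 12 (E)-8-[1-(dimethylamino)-3-(tert-butyldimethylsilyloxy)buta-1,3-dien-2-yl]-5,7-bis(benzyloxy)-4'-methoxyflavone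
Conditions: TBSOTf (1.3 equiv), Et3N (3 equiv), CH2Cl2, 0 °C; cold aq. NaHCO3 wash, no chromatography
Reagents that add atoms: tert-butyldimethylsilyl triflate, CC(C)(C)[Si](C)(C)OS(=O)(=O)C(F)(F)F
Why: In this soft enolisation, as used for 1-amino-3-siloxydienes, the triflate silylates the most basic oxygen (the vinylogous amide) to a siloxy-iminium ion whose only removable protons sit on the methyl group, so Et3N unveils the terminal CH2, the E enamine geometry is kept and the flavone never meets a strong base.

Step 9
Reactants: 12 (E)-8-[1-(dimethylamino)-3-(tert-butyldimethylsilyloxy)buta-1,3-dien-2-yl]-5,7-bis(benzyloxy)-4'-methoxyflavone; 13 methyl propiolate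
Product: 15 methyl 4-(tert-butyldimethylsilyloxy)-3-[5,7-bis(benzyloxy)-4'-methoxyflavon-8-yl]benzoate, via cyclohexa-1,4-diene cycloadduct 14 (not isolated)
Conditions: 13 (3 equiv), toluene, 25 → 80 °C, Ar
Reagents that add atoms: none
Why: The donor-rich diene 12 adds to the electron-poor alkyne 13 in an asynchronous but concerted normal-demand [4+2] cycloaddition, in which the CH2 terminus (future C5') leads bond formation to the unsubstituted alkyne carbon (C6') and the aminated terminus (C2') then closes onto the ester-bearing carbon (C1'). Ring B is thus closed in an intermolecular six-membered (4+2) mode to give the 1,4-cyclohexadiene 14, and thermal 1,4-loss of dimethylamine (N from C2', H from C5') aromatises it with the O4' silyl ether intact. The closest known reaction type is the Diels–Alder/elimination benzannulation of 1-amino-3-siloxy- and 1-alkoxy-3-siloxybutadienes with propiolates to 4-oxygenated benzoates. The only stereocentre formed, C2' of 14, is transient and disappears on aromatisation, so no stereocontrol is needed. The selectivity required is regiochemical (ester para and flavonyl ortho to O4'), and it is secured because the amino and siloxy donors act together to place the largest coefficient on C5' while the ester polarises the alkyne in the matching sense. The di-ortho-substituted flavonyl group stands perpendicular to the diene, penalises the s-trans rotamer through contact with the terminal CH2, and leaves the slim, linear alkyne room to reach both termini.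

Step 10
Reactants: 15 methyl 4-(tert-butyldimethylsilyloxy)-3-[5,7-bis(benzyloxy)-4'-methoxyflavon-8-yl]benzoate
Product: 17 methyl 4-(benzyloxy)-3-[5,7-bis(benzyloxy)-4'-methoxyflavon-8-yl]benzoate, via desilylated phenol 16 (not isolated)
Conditions: CsF (2 equiv), BnBr (1.5 equiv), DMF, rt
Reagents that add atoms: benzyl bromide, BrCc1ccccc1
Why: Fluoride cleaves the aryl silyl ether and the phenoxide set free is benzylated in the same flask (Williamson etherification), which exchanges a base-labile group for one that survives steps 11 and 12 and leaves in step 13 together with the others.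

Step 11
Reactants: 17 methyl 4-(benzyloxy)-3-[5,7-bis(benzyloxy)-4'-methoxyflavon-8-yl]benzoate; 2 1-[2,4-bis(benzyloxy)-6-hydroxyphenyl]ethanone
Product: 18 1-[2,4-bis(benzyloxy)-6-hydroxyphenyl]-3-{4-(benzyloxy)-3-[5,7-bis(benzyloxy)-4'-methoxyflavon-8-yl]phenyl}propane-1,3-dione
Conditions: 2 (1.5 equiv), LiN(SiMe3)2 (4.5 equiv), THF, −78 → 0 °C; then 17, 0 → 45 °C; aq. HCl
Reagents that add atoms: none
Why: Crossed Claisen condensation of an o-hydroxyacetophenone dianion with a non-enolisable aryl ester is a standard entry to flavone diketones: only 2 can form an enolate, only 17 offers an ester carbonyl, irreversible deprotonation of the product drives the equilibrium, and any reversible opening of the unit 2 pyranone would be repaired in step 12.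

Step 12
Reactants: 18 1-[2,4-bis(benzyloxy)-6-hydroxyphenyl]-3-{4-(benzyloxy)-3-[5,7-bis(benzyloxy)-4'-methoxyflavon-8-yl]phenyl}propane-1,3-dione
Product: 19 5,7,4',5'',7''-penta-O-benzylpodocarpusflavone A
Conditions: p-TsOH·H2O (0.5 equiv), DMSO, 90 °C
Reagents that add atoms: none
Why: This is the same acid-catalysed cyclodehydration as in step 5: the single free phenol of 18 closes ring C of unit 1 onto the carbonyl next to ring B, and because O5'' stays benzylated the unit 2 pyranone has no second phenol to re-close on, which excludes a Wessely–Moser isomerisation.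

Step 13
Reactants: 19 5,7,4',5'',7''-penta-O-benzylpodocarpusflavone A
Product: 20 podocarpusflavone A
Conditions: H2 (1 atm), Pd/C (10 wt %), THF–MeOH (1:1), rt
Reagents that add atoms: none
Why: Catalytic hydrogenolysis cleaves all five benzylic C–O bonds under neutral conditions, the aryl methyl ether on C4''' is inert, the pyranone double bonds are reduced far more slowly than benzyl ethers are cleaved, and the absence of acid rules out migration of the linkage from C8'' to C6''.

Compound list
1 | 2,4,6-trihydroxyacetophenone | CC(=O)c1c(O)cc(O)cc1O | starting material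
2 | 1-[2,4-bis(benzyloxy)-6-hydroxyphenyl]ethanone | CC(=O)c1c(O)cc(OCc2ccccc2)cc1OCc1ccccc1 | intermediate
3 | allyl bromide | C=CCBr | starting material
4 | 1-[2-(allyloxy)-4,6-bis(benzyloxy)phenyl]ethanone | CC(=O)c1c(OCC=C)cc(OCc2ccccc2)cc1OCc1ccccc1 | intermediate
5 | 1-[3-allyl-4,6-bis(benzyloxy)-2-hydroxyphenyl]ethanone | CC(=O)c1c(O)c(CC=C)c(OCc2ccccc2)cc1OCc1ccccc1 | intermediate
6 | 4-methoxybenzoyl chloride | COc1ccc(cc1)C(Cl)=O | starting material
7 | 1-[3-allyl-4,6-bis(benzyloxy)-2-hydroxyphenyl]-3-(4-methoxyphenyl)propane-1,3-dione | COc1ccc(cc1)C(=O)CC(=O)c1c(O)c(CC=C)c(OCc2ccccc2)cc1OCc1ccccc1 | intermediate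
8 | 8-allyl-5,7-bis(benzyloxy)-4'-methoxyflavone | C=CCc1c(OCc2ccccc2)cc(OCc2ccccc2)c2c1oc(cc2=O)-c1ccc(OC)cc1 | intermediate
9 | 5,7-bis(benzyloxy)-4'-methoxy-8-(2-oxopropyl)flavone | CC(=O)Cc1c(OCc2ccccc2)cc(OCc2ccccc2)c2c1oc(cc2=O)-c1ccc(OC)cc1 | intermediate
10 | N,N-dimethylformamide dimethyl acetal | COC(OC)N(C)C | starting material
11 | (E)-5,7-bis(benzyloxy)-8-[1-(dimethylamino)-3-oxobut-1-en-2-yl]-4'-methoxyflavone | CN(C)/C=C(\c1c(OCc2ccccc2)cc(OCc2ccccc2)c2c1oc(cc2=O)-c1ccc(OC)cc1)C(C)=O | intermediate
12 | (E)-8-[1-(dimethylamino)-3-(tert-butyldimethylsilyloxy)buta-1,3-dien-2-yl]-5,7-bis(benzyloxy)-4'-methoxyflavone | CN(C)/C=C(\c1c(OCc2ccccc2)cc(OCc2ccccc2)c2c1oc(cc2=O)-c1ccc(OC)cc1)C(=C)O[Si](C)(C)C(C)(C)C | intermediate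
13 | methyl propiolate | COC(=O)C#C | starting material
14 | methyl 6-(dimethylamino)-4-(tert-butyldimethylsilyloxy)-5-[5,7-bis(benzyloxy)-4'-methoxyflavon-8-yl]cyclohexa-1,4-diene-1-carboxylate (racemic, transient) | COC(=O)C1=CCC(O[Si](C)(C)C(C)(C)C)=C(C1N(C)C)c1c(OCc2ccccc2)cc(OCc2ccccc2)c2c1oc(cc2=O)-c1ccc(OC)cc1 | intermediate
15 | methyl 4-(tert-butyldimethylsilyloxy)-3-[5,7-bis(benzyloxy)-4'-methoxyflavon-8-yl]benzoate | COC(=O)c1ccc(O[Si](C)(C)C(C)(C)C)c(c1)-c1c(OCc2ccccc2)cc(OCc2ccccc2)c2c1oc(cc2=O)-c1ccc(OC)cc1 | intermediate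
16 | methyl 4-hydroxy-3-[5,7-bis(benzyloxy)-4'-methoxyflavon-8-yl]benzoate (present in the flask as its caesium phenoxide) | COC(=O)c1ccc(O)c(c1)-c1c(OCc2ccccc2)cc(OCc2ccccc2)c2c1oc(cc2=O)-c1ccc(OC)cc1 | intermediate
17 | methyl 4-(benzyloxy)-3-[5,7-bis(benzyloxy)-4'-methoxyflavon-8-yl]benzoate | COC(=O)c1ccc(OCc2ccccc2)c(c1)-c1c(OCc2ccccc2)cc(OCc2ccccc2)c2c1oc(cc2=O)-c1ccc(OC)cc1 | intermediate
18 | 1-[2,4-bis(benzyloxy)-6-hydroxyphenyl]-3-{4-(benzyloxy)-3-[5,7-bis(benzyloxy)-4'-methoxyflavon-8-yl]phenyl}propane-1,3-dione | O=C(CC(=O)c1c(O)cc(OCc2ccccc2)cc1OCc1ccccc1)c1ccc(OCc2ccccc2)c(c1)-c1c(OCc2ccccc2)cc(OCc2ccccc2)c2c1oc(cc2=O)-c1ccc(OC)cc1 | intermediate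
19 | 5,7,4',5'',7''-penta-O-benzylpodocarpusflavone A | COc1ccc(cc1)-c1cc(=O)c2c(OCc3ccccc3)cc(OCc3ccccc3)c(c2o1)-c1cc(ccc1OCc1ccccc1)-c1cc(=O)c2c(OCc3ccccc3)cc(OCc3ccccc3)cc2o1 | intermediate
20 | podocarpusflavone A | COc1ccc(-c2cc(=O)c3c(O)cc(O)c(-c4cc(-c5cc(=O)c6c(O)cc(O)cc6o5)ccc4O)c3o2)cc1 | target

Total step count: 13. Longest linear sequence: 13 steps (1 to 20). Compound 2 is made once and used in steps 2 and 11, so the second flavone half costs no extra steps.

Steps most likely to fail

Step 9. The out-of-plane flavonyl group next to the bond-forming terminus may slow the cycloaddition so much that hydrolysis of the silyl dienol ether, or attack of the liberated amine on the substrate, outruns ring formation.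
The fallback makes the C3'–C8'' bond by cross-coupling instead of building ring B. It sets out from 2 and comes back at 17. Iodination of 2 ortho to the free phenol (N-iodosuccinimide, DMF, 0 °C) should give 1-[4,6-bis(benzyloxy)-2-hydroxy-3-iodophenyl]ethanone F1. C-acylation with 6 under the conditions of step 4 leads to 1-[4,6-bis(benzyloxy)-2-hydroxy-3-iodophenyl]-3-(4-methoxyphenyl)propane-1,3-dione F2, and cyclodehydration as in step 5 leads to 5,7-bis(benzyloxy)-8-iodo-4'-methoxyflavone F3. In parallel, commercial methyl 3-bromo-4-hydroxybenzoate is benzylated (BnBr, K2CO3, DMF) to methyl 4-(benzyloxy)-3-bromobenzoate F4. Miyaura borylation (B2pin2, PdCl2(dppf), KOAc, dioxane, 90 °C) then gives methyl 4-(benzyloxy)-3-(4,4,5,5-tetramethyl-1,3,2-dioxaborolan-2-yl)benzoate F5. Suzuki–Miyaura coupling of F3 and F5 (Pd(OAc)2, SPhos, K3PO4, toluene–H2O, 90 °C) delivers 17.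

Step 7. Condensation may take place at the unhindered methyl group, or at both α-positions, instead of at the crowded benzylic CH2.
The fallback builds the vinylogous amide from the other side, so that only one site can be acylated. It sets out from 8 and comes back at 11. Lemieux–Johnson cleavage of the allyl group (cat. OsO4, NaIO4, 2,6-lutidine, dioxane–H2O) should give [5,7-bis(benzyloxy)-4'-methoxyflavon-8-yl]acetaldehyde F6. Condensation with dimethylamine (2 M in THF, MgSO4, 0 °C → rt) gives the conjugated enamine (E)-5,7-bis(benzyloxy)-8-[2-(dimethylamino)vinyl]-4'-methoxyflavone F7. Stork-type C-acylation with acetyl chloride and Et3N (CH2Cl2, 0 °C) can place the acetyl group only on the aryl-bearing enamine carbon, which gives 11.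

Step 11. Intermolecular acyl transfer to the deactivated 4-alkoxybenzoate may be so slow that base-induced degradation of the unit 2 pyranone or simple recovery of both partners prevails.
The fallback makes the C–C bond intramolecularly. It sets out from 17 and comes back at 18. Saponification (LiOH, THF–MeOH–H2O, 40 °C, then dilute HCl) should give 4-(benzyloxy)-3-[5,7-bis(benzyloxy)-4'-methoxyflavon-8-yl]benzoic acid F8. Steglich-type esterification with 2 (EDC·HCl, DMAP, CH2Cl2) gives 2-acetyl-3,5-bis(benzyloxy)phenyl 4-(benzyloxy)-3-[5,7-bis(benzyloxy)-4'-methoxyflavon-8-yl]benzoate F9. Baker–Venkataraman rearrangement (KOH, pyridine, 50 °C) then shifts the aroyl group from oxygen to the acetyl carbon to give 18.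

Further compounds
F1 | step 9 | 1-[4,6-bis(benzyloxy)-2-hydroxy-3-iodophenyl]ethanone | CC(=O)c1c(O)c(I)c(OCc2ccccc2)cc1OCc1ccccc1
F2 | step 9 | 1-[4,6-bis(benzyloxy)-2-hydroxy-3-iodophenyl]-3-(4-methoxyphenyl)propane-1,3-dione | COc1ccc(cc1)C(=O)CC(=O)c1c(O)c(I)c(OCc2ccccc2)cc1OCc1ccccc1
F3 | step 9 | 5,7-bis(benzyloxy)-8-iodo-4'-methoxyflavone | COc1ccc(cc1)-c1cc(=O)c2c(OCc3ccccc3)cc(OCc3ccccc3)c(I)c2o1
F4 | step 9 | methyl 4-(benzyloxy)-3-bromobenzoate | COC(=O)c1ccc(OCc2ccccc2)c(Br)c1
F5 | step 9 | methyl 4-(benzyloxy)-3-(4,4,5,5-tetramethyl-1,3,2-dioxaborolan-2-yl)benzoate | COC(=O)c1ccc(OCc2ccccc2)c(c1)B1OC(C)(C)C(C)(C)O1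
F6 | step 7 | [5,7-bis(benzyloxy)-4'-methoxyflavon-8-yl]acetaldehyde | O=CCc1c(OCc2ccccc2)cc(OCc2ccccc2)c2c1oc(cc2=O)-c1ccc(OC)cc1
F7 | step 7 | (E)-5,7-bis(benzyloxy)-8-[2-(dimethylamino)vinyl]-4'-methoxyflavone | CN(C)/C=C/c1c(OCc2ccccc2)cc(OCc2ccccc2)c2c1oc(cc2=O)-c1ccc(OC)cc1
F8 | step 11 | 4-(benzyloxy)-3-[5,7-bis(benzyloxy)-4'-methoxyflavon-8-yl]benzoic acid | OC(=O)c1ccc(OCc2ccccc2)c(c1)-c1c(OCc2ccccc2)cc(OCc2ccccc2)c2c1oc(cc2=O)-c1ccc(OC)cc1
F9 | step 11 | 2-acetyl-3,5-bis(benzyloxy)phenyl 4-(benzyloxy)-3-[5,7-bis(benzyloxy)-4'-methoxyflavon-8-yl]benzoate | CC(=O)c1c(OC(=O)c2ccc(OCc3ccccc3)c(c2)-c2c(OCc3ccccc3)cc(OCc3ccccc3)c3c2oc(cc3=O)-c2ccc(OC)cc2)cc(OCc2ccccc2)cc1OCc1ccccc1
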